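The constants used here are those of an exercise; the result is computed.

The target is the small peak I reckoned here: a balance share of a pair, taken on a split made earlier.

substrate 0.40 M; time 50 min

- which holds at 50 min: what has brought the reaction to rest, or that it has not come to rest (all of the substrate has reacted / it is still moving / forward and back rates have come level)
- how much target there is at 50 min, in percent of the substrate charged

- a species is counted by the substrate in it: one self-condensation product or side product counts as two
- a doubled species enters its step squared and goes two at a time
- the reaction counts as stopped when no species that holds the substrate changes by six tenths of a point or more over the second half of the time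
- run time (flask): 50 min

    target ⇌ isomer of the product (K1 = 31.3, k1 = 0.0414 s⁻¹)
    2 substrate → self-condensation product (k2 = 0.0352 M⁻¹ s⁻¹)
    substrate → target, rate k3*[substrate]/(1 + ([substrate]/sat3)) (sat3 = 0.227 M, k3 = 0.0374 s⁻¹)
    substrate + target → side product (k4 = 0.00167 M⁻¹ s⁻¹)

1. Target and isomer of the product exchange with relaxation time 1/(k1(1+1/K1)) = 0.390 min, far shorter than the 17 min half-life of target by the step to side product alone, with substrate as charged. So I let f = 1/(1+K1) = 3.10%, the balance share of target in the pair, carry the small peak, and reckoned the pair instead.

2. One extreme: with the whole charge passing to the pair, target is f itself, 3.10%.

3. Other extreme: the split stays as at the start. There substrate goes to target at 0.48 of its rate to self-condensation product (the selectivity factor), so the pair gets 32.5% and target 1.01%.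

4. The flask lies between, because the share s reaching the pair, which is the use of substrate towards target over that use plus its use by self-condensation, rises as substrate falls, to 58.5% at half the charge. Averaging s at zero, half and full charge, the middle weighted 4 times, I got a pair of 61.1% and target of 1.89%.

5. Late on, substrate has a lifetime of 1/k3 = 0.446 min, far shorter than 50 min, and no step returns it. So I expected the flask to end with its substrate reacted.

The forecast said 1.89% (1.8% to 2%) and "forward and back rates have come level", holding that “The target–isomer pair relaxes in under a minute”. We agreed on target and differed on the ending.

The flask gave 1.89% of target, and all of the substrate has reacted: substrate stood at 0% of its charge at 50.0 min, having dropped under a fiftieth at 1.86 min. For the neighbour flask charged with 1.0 M of substrate, the same average of s gave a pair of 34.8%, and f of that is 1.08%. That neighbour flask read 1.07% of target.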